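The ratio to look at is 0.588 /M/h to 0.226 /M/h: the climb of the reciprocal of [J] per hour, from the second reading to the last, in the theta run and in the gamma run. A rate that goes as J squared makes that reciprocal climb in a straight line, and these runs nearly do.

| setting | theta | delta | beta | gamma | alpha |
|---|---|---|---|---|---|
| J | 0.120 M | 0.0600 M | 0.0600 M | 0.120 M | 0.240 M |
| Q | 0.00960 M | 0.00960 M | 0.00960 M | 0.00480 M | 0.00320 M |
| time |  |  |  |  | 9.7 h |

| run | time / h | [J] / M |
|---|---|---|
| theta run | 1.9 | 0.1134 |
| theta run | 3.9 | 0.1015 |
| theta run | 5.8 | 0.0920 |
| theta run | 7.8 | 0.0832 |
| theta run | 9.7 | 0.0754 |
| delta run | 1.9 | 0.0578 |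
| delta run | 3.9 | 0.0545 |
| delta run | 5.8 | 0.0515 |
| delta run | 7.8 | 0.0480 |
| delta run | 9.7 | 0.0459 |
| beta run | 1.9 | 0.0584 |
| beta run | 3.9 | 0.0548 |
| beta run | 5.8 | 0.0512 |
| beta run | 7.8 | 0.0486 |
| beta run | 9.7 | 0.0445 |
| gamma run | 1.9 | 0.1175 |
| gamma run | 3.9 | 0.1127 |
| gamma run | 5.8 | 0.1078 |
| gamma run | 7.8 | 0.1023 |
| gamma run | 9.7 | 0.0982 |

(standard deviation of a reading: 4 × 10⁻⁴ M)

- the exponent of [Q] in the starting rate at the charge of the theta run (at the point where two percent of the J have become G)
- the exponent of [J] in the starting rate at the charge of the theta run (at the point where two percent of the J have become G) (one fixed amount of G, the same in the runs compared)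
- the delta run starts with 0.0600 M less of J than the theta run, and with no G. Compared where both hold the same amount of J, once fifteen percent of what the delta run was charged with has turned into G, is the delta run faster, slower or alike (within a tenth)?
- J in the alpha run at 9.7 h, as a share of the J charged

- Overall: J -> G, with Q as catalyst.
- Constant volume, constant temperature.
- What is held in complexes is read along with the free species.
- An order is taken over about fifteen percent of the charge, up and down.

The theta run has twice the Q of the gamma run, yet it climbs 2.60 times as fast, more than the charge alone suggests. So suppose a fixed amount of Q does no work and the climb follows what remains. Setting the ratio of the two remainders equal to 2.60 gives 1.81 mM, the dead catalyst: the amount of Q taken off each charge before counting. On this picture the late order in Q is the charge over the charge minus the dead catalyst, or 1.23 for the theta run.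

The theta line also starts late. Carried back to the charge, the theta line leaves at 79.0 min, an induction period. Two percent of the theta charge is 2.40 mM, less than the 6.60 mM gone by 1.9 h, so the asked exponents are taken early, near that lag. I expect them below the late values, by an amount these readings don't give.

Now the alpha run. Its working Q is 1.39 mM, a share 0.179 of the theta run's, so I take its climb as 0.105 /M/h. Over 8.38 h past the lag, assumed the same as in the theta run, that leaves 0.198 M, or 82.5% of the charge.

The weak link is the constant climb, because the alpha run is charged with more J than the theta run. The delta and beta runs together climb 0.660 /M/h at a mean J of 0.0499 M, faster than the theta run at 0.0885 M. Let the climb fall as one over one plus J per a brake concentration. These readings put the brake at 0.263 M, which makes the late order in J 1.69 at the theta charge. At the alpha run's reckoned mean J of 0.219 M the reckoned climb drops to 0.0767 /M/h, so I commit to 86.6%. With no term for G in this reckoning, I call the comparison alike.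

The forecast gave 1.4 for Q, 1.7 for J, alike, and 81% (from 76% to 87%) for the alpha run, suspecting “a dimer-active catalyst or a small poison”.

The alpha run holds 87.1% of its J at 9.7 h.

    Jy + J ⇌ QJ, settled at all times (1.810 /M)
    QJ + J ⇌ QJ2, settled at all times (3.970 /M)
    QJ2 → G + QJ (12.71 /h)
    Jy + Ja → Qa
    Q → Jy (1.094 /h)

Where two percent of the J has become G at the theta charge, the exponents are 0.79 in Q and 1.1 in J, and at equal J the delta run and the theta run go alike. Put the dead catalyst on the gamma run: the theta run needs 14.2 h past the lag for the G made to come to half of the J charged, and a working Q of 2.99 mM in the gamma run against 7.79 mM in the theta run stretches that to 38.2 h with the same lag added back. In the gamma run the G made comes to half of the J charged at 37.4 h.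

Readings and results are simulated for substances that don't exist; noise was put on by code.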